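## Structural features

The target is a labdane: a trans-fused decalin (ring A = C1–C5 and C10 with a gem-dimethyl C4 and an axial methyl on C10; ring B = C5–C10) that carries at C9 an equatorial (E)-3-methylpenta-2,4-dienyl chain (C11–C16). Ring B is fully substituted, with five contiguous stereocentres C5–C9 next to the quaternary C10. C6 bears an equatorial α-angelate, C7 an equatorial β-hydroxyl, and C8 an equatorial α-hydroxyl beside an axial β-methyl, so O6/O7 and O7/O8 are both trans-diequatorial pairs that no single syn or anti addition to an alkene delivers. The fragile groups are:

- the angelate, which can isomerise Z to E, migrate to O7, or be cleaved by hydride;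
- the terminal conjugated diene, which is sensitive to acid (ether formation with the 8-hydroxyl) and to oxidants;
- the tertiary 8-hydroxyl, which is β to C6 and to C11 and invites retro-aldol cleavage or elimination whenever either is a carbonyl.

The real difficulties are the absolute configuration of quaternary C10, the C9 hydrogen between two fully substituted carbons, and acylating only the most hindered of three neighbouring hydroxyls. The key step exploits the fact that C6 is a single oxygenated carbon between C5 and C7. Ring B can therefore be cut into carbon monoxide and the five-carbon unit C5–C10–C9–C8–C7, held as a vinylcyclopropane fused to ring A whose strained C5–C9 bond is absent from the target. After that step only C10 is a carried stereocentre; every other centre is set relative to it, using the axial methyls on C4, C8 and C10 that close the β face.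

## Logic of the disconnections

**26 to 25.** The C7–H bond is cut (alcohol back to ketone). Hydride should enter C7 axially from the α face, anti to the axial C8 methyl, so the one centre that a syn-dihydroxylation sets wrongly is corrected last and O7 never needs a protecting group. The forward step must leave the ester and diene alone and must not let the acyl group migrate.

**25 to 24.** Only the oxidation level at C7 changes. This erases the axial 7α-hydroxyl and makes O6 the only acylated oxygen next to a carbonyl. It needs an oxidant that takes a hindered secondary alcohol and spares the tertiary one and the diene.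

**24 to 21 and 22.** The C6–O acyl bond is cut. The hydride- and base-sensitive Z ester enters after every reduction and olefination. In 21 the 6,7-diol is cis with O6 equatorial and O7 axial, so the tin acetal 23 can tell them apart. The step must be regioselective and must not isomerise the Z double bond.

**21 to 20 to 19.** C14=C15 and then C12=C13 are cut. A stabilised ylide gives the E trisubstituted alkene and a methylene transfer completes the diene, which therefore appears only after all oxidations of ring B. Both olefinations must tolerate three free hydroxyls.

**19 to 18.** The C6–O and C7–O bonds are cut. A syn-dihydroxylation from the open α face fixes C6 in its final configuration. The oxidant must not touch the lactol.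

**18 to 16 (through 17).** The C11–C12 bond is cut, a one-carbon extension of the aldehyde. The new aldehyde is caught by the 8-hydroxyl as a lactol, which protects both. The forward step must avoid retro-aldol cleavage of the β-hydroxy aldehyde.

**16 to 15 to 14.** Redox adjustment at C11 only; the ester of the key step becomes the aldehyde.

**14 to 12 (through 13).** The C6=C7 alkene is traded for the C6 carbonyl and the C7–O bond of an epoxide (reductive 1,3-transposition). One operation then supplies both the 8α-hydroxyl and the alkene needed for the diol. It demands the epoxide on the α face. An 8,9-epoxide was not chosen, because next to the C6 ketone it would open by enolisation at C7.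

**12 to 10 (through 11).** The two epoxide C–O bonds and the C9–H bond are cut. The ketone/enoate pair of 10 is a vinylogous β-keto ester that moves its double bond into conjugation with the ketone; the resulting enone accepts a nucleophilic oxidant at C8. The step must attack the α face and leave the ester β at C9.

**10 to 7 and 8 (through 9).** The C5–C6 and C6–C7 bonds are cut: ring B falls apart into carbon monoxide and a vinylcyclopropane. All ring B functionality disappears, and one stereocentre (C10) remains. The forward step must cleave C5–C9 and not C9–C10, insert CO, and allow C5 to be epimerised to the trans fusion.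

**7 to 4 and 6.** The C5–C9 and C9–C10 bonds of the cyclopropane are cut, a [2+1] addition of a vinylcarbene to a ring alkene. The face of addition sets C10; the configuration at the carbene carbon is irrelevant. The demand is enantioface selection on a hindered trisubstituted alkene without allylic C–H insertion.

**6 to 5, and 4 to 3 to 1 and 2.** The C–N2 bond comes from a deconjugative diazo transfer to a commodity enoate. The ring alkene comes from a ketone by way of its sulfonylhydrazone, which fixes the double-bond position unambiguously.

## Other disconnections considered

**Alternative 1:** The cut runs through C5–C10 and C8–C9, so both rings come from one open chain, the trienimide A1. In an intramolecular Diels–Alder reaction promoted by Cu(SbF6)2 (divalent copper) and a chiral tert-butyl bis(oxazoline), the (E,Z)-silyloxydiene C5=C6–C7=C8 would add to the enoyl unit C9=C10 and give cycloadduct A2.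

- In its favour: one catalytic step closes rings A and B and fixes C5, C8, C9 and C10 together. A2 already has the C6=C7 alkene, the 8α-oxygen and the C11 carbonyl; it is the silyl ether and imide counterpart of 14, so steps 8–16 would apply from there.
- Where it is better than the chosen plan: C9 is set directly and not through a tautomer equilibrium, and steps 5–7 become unnecessary.
- Against it here: the dienophile carbon C10 is β,β-disubstituted, a class that chelating copper catalysts activate poorly. The diene terminus C8 is fully substituted and must be a geometrically pure Z silyl enol ether, which a strong Lewis acid may cleave or divert into a stepwise Michael pathway with loss of the ring fusion control. A1 itself would need perhaps eight to ten linear steps with two trisubstituted alkene geometries.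
- Comparison: a concerted cycloaddition against an organometallic ring expansion. Both concentrate the risk in one demanding step. The overall step count is expected to be comparable, with the alternative shorter after its key step and longer before it.

**Alternative 2:** The cut is C1–C10 and C4–C5: ring A is built onto a preformed ring B. 2,6-Dimethyl-1,4-benzoquinone A3 and allylidenecyclopropane A4 would combine under a chiral oxazaborolidinium triflimide bound to the unhindered carbonyl, which selects one of the two enantiotopic faces of a methyl-bearing double bond. Base would then epimerise C5 to give the trans-fused enedione A5, with the spirocyclopropane as a latent gem-dimethyl group.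

- In its favour: the quaternary C10 is set by a catalyst class with broad precedent on quinones, which is firmer ground than step 4 of the chosen plan; on this point the alternative is better. The partners are simple, and the C5 epimerisation next to the C6 carbonyl is the same device as in the chosen plan (equal).
- Against it here: A5 has no C11 and carries a ketone at C9. The side chain would have to be attached to the most hindered carbonyl and the C9 oxygen then removed with control of the C9 hydrogen. The cyclopropane must be hydrogenolysed and the C2=C3 alkene saturated, the two ring B carbonyls must be told apart, and the trans-diol problem at C7/C8 remains.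
- Comparison: both plans deliver the C6 oxygen. The chosen plan also places C11 and C17 on the right carbons from the start, so fewer C–C and redox steps follow its key step. Step economy of the alternative is expected to be poorer although its key step is the more secure.

**Alternative 3:** The cut is the C9–C10 bond: ring B is closed last, from the ynoate A6, a ring A cyclohexene that already carries the oxygenated chain. Fe(acac)3 and phenylsilane would deliver a hydrogen atom to C1, and the tertiary C10 radical would add to C9 of the alkynoate to give decalin A7 with an exocyclic C9=C11 enoate.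

- In its favour: radical conjugate addition is among the best ways to form a hindered quaternary carbon. The three oxygens are installed on an open chain and are differentiated in A7 (silyl on O6, p-methoxybenzyl on O7, free O8), so acylation of O6 needs no regiochemical device; on this point the alternative is better than step 14. C11 arrives at the ester level, equal to 14.
- Against it here: the configuration of C10 would depend on the chair preference of a cyclisation with three stereocentres on the tether. C9–H would still have to be set by a later reduction of the exocyclic enoate. The C6–C8 triad must be built next to C5 on an enantiopure ring A fragment, and the oxidative removal of the benzyl ether must precede the diene.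
- Comparison: substrate-controlled radical closure against catalyst-controlled carbene addition followed by carbonylation. There are fewer redox corrections on ring B but a longer preparation of A6. The total is expected to be similar or longer.

Key step: step 5

Convention: labdane (drimane) numbering is used for all decalin compounds; β is the face of the C10 methyl group, α the opposite face; C11 is the carbon attached to C9.

Assumption: under the DBU that sets the ring fusion in step 5, ketone 10 is expected to equilibrate with its conjugated 7-ene tautomer 11 (the Hagemann's ester pattern); the material is numbered as the 8-ene and carried on unseparated, because step 6 passes through 11 in any case.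

Step 1
Reactants: 1 2,2,6-trimethylcyclohexan-1-one; 2 p-toluenesulfonyl hydrazide
Product: 3 2,2,6-trimethylcyclohexanone p-toluenesulfonylhydrazone
Conditions: EtOH, HCl (cat.), reflux
Reagents that add atoms: none
Why: Acid-catalysed hydrazone condensation; the hindered carbonyl needs prolonged heating, and the NHTs group should sit syn to the less hindered CH(CH3) side, which is the side that must be deprotonated next.

Step 2
Reactants: 3 2,2,6-trimethylcyclohexanone p-toluenesulfonylhydrazone
Product: 4 1,3,3-trimethylcyclohex-1-ene
Conditions: n-BuLi (3 equiv), TMEDA, hexane, −78 °C to rt; H2O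
Reagents that add atoms: none
Why: Shapiro reaction: the dianion can form only at the single α-C–H, loss of sulfinate and N2 gives the vinyllithium, and protonation places the double bond between the methyl-bearing carbon and the carbon next to the gem-dimethyl group; the stereocentre of 1 is destroyed.

Step 3
Reactants: 5 methyl 3-methylbut-2-enoate
Product: 6 methyl 2-diazo-3-methylbut-3-enoate
Conditions: 4-acetamidobenzenesulfonyl azide, DBU, MeCN, 0 °C to rt; used at once
Reagents that add atoms: 4-acetamidobenzenesulfonyl azide, CC(=O)Nc1ccc(cc1)S(=O)(=O)N=[N+]=[N-]
Why: Deconjugative Regitz diazo transfer: DBU forms the γ-deprotonated dienolate, which attacks the sulfonyl azide at the α-carbon and leaves the isopropenyl group; the vinyldiazoacetate cyclises to a pyrazole on standing and is therefore not stored.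

Step 4
Reactants: 4 1,3,3-trimethylcyclohex-1-ene; 6 methyl 2-diazo-3-methylbut-3-enoate
Product: 7 methyl (1S,6R,7R)-1,5,5-trimethyl-7-(prop-1-en-2-yl)bicyclo[4.1.0]heptane-7-carboxylate
Conditions: Rh2(DOSP)4 (1 mol %; ligand antipode chosen for the 1S,6R bicycle; DOSP = N-(4-dodecylbenzenesulfonyl)prolinate), 4 (5 equiv), pentane, −40 to 0 °C, slow addition of 6
Reagents that add atoms: none
Why: Proposed new method: [2+1] addition of a rhodium-bound donor/acceptor vinylcarbene to a hindered trisubstituted cycloalkene; the carbenoid should approach end-on at the less substituted C2–H terminus in a concerted asynchronous addition, the chiral pocket choosing the enantioface and so the configuration of C1 of the bicycle (C10), while the usual competitor, allylic C–H insertion next to the CH terminus, is shut off because that carbon is the quaternary C3 of 4; the closest known reaction type is the Rh2(DOSP)4-catalysed cyclopropanation of cis-disubstituted and 1,1-disubstituted alkenes by methyl vinyldiazoacetates; the configuration at C7 does not matter because that carbon becomes trigonal in step 5.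

Step 5
Reactants: 7 methyl (1S,6R,7R)-1,5,5-trimethyl-7-(prop-1-en-2-yl)bicyclo[4.1.0]heptane-7-carboxylate; 8 carbon monoxide
Product: 10 methyl 6-oxodrim-8-en-11-oate (5α-H), via cis-fused 5β-H ketone 9 (not isolated)
Conditions: [Rh(CO)2Cl]2 (5 mol %), CO (1 atm), toluene, 90 °C; then DBU (0.3 equiv), 60 °C, same flask
Reagents that add atoms: none
Why: Monovalent rhodium should add oxidatively into the C5–C9 bond to give a trivalent σ-alkyl π-allyl rhodacycle (Rh–C5, allyl C9–C8–C7), driven by release of cyclopropane strain. CO then inserts into Rh–C5 with retention, and acyl–allyl reductive elimination at the unsubstituted terminus C7 closes ring B as a six-membered β,γ-unsaturated ketone; this is a carbonylative [5+1] ring expansion, and the closest known reaction type is the rhodium-catalysed [5+1] carbonylation of vinylcyclopropanes to cyclohexenones. Ring B is thus closed by two bonds to the incoming carbon: C5–C6 by migratory insertion and C6–C7 by reductive elimination. The step needs cleavage of C5–C9 and not C9–C10; rhodium should prefer the secondary C5 over the quaternary C10, and the ester on C9 stabilises the allyl fragment. Because C4 and C10 are quaternary the Rh–C5 alkyl has no β-hydrogen, so β-hydride loss cannot compete with CO insertion, and closure at C9 would give a strained cyclobutanone. The new stereocentre C5 is formed cis in 9 by retention and is then epimerised by DBU next to the ketone to the trans fusion, the controlling element being the quaternary C10 set in step 4. C9 becomes trigonal, which is why its configuration in 7 is irrelevant.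

Step 6
Reactants: 10 methyl 6-oxodrim-8-en-11-oate
Product: 12 methyl 7α,8α-epoxy-6-oxodriman-11-oate, via conjugated 7-ene tautomer 11 (not isolated)
Conditions: t-BuOOH (decane solution), DBU, CH2Cl2, argon, 0 °C to rt
Reagents that add atoms: tert-butyl hydroperoxide, CC(C)(C)OO
Why: Weitz–Scheffer epoxidation: DBU equilibrates 10 with enone 11, and the peroxide anion should add to C8 from the α face, anti to the axial C10 methyl, the enolate then closing the epoxide at C7. By the Curtin–Hammett principle the C9 epimer whose α face is free (9α-H, ester β) should be the one consumed, so C8 and C9 are set together. DBU is too weak to enolise the ester of 12, which protects C9 and the epoxide from β-elimination.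

Step 7
Reactants: 12 methyl 7α,8α-epoxy-6-oxodriman-11-oate
Product: 14 methyl 8α-hydroxydrim-6-en-11-oate, via epoxy hydrazone 13 (not isolated)
Conditions: N2H4·H2O, AcOH (cat.), MeOH, 0 °C to rt
Reagents that add atoms: none
Why: Wharton transposition: the C6 hydrazone opens the epoxide at C7, the alkenyl diazene loses N2, and the C6=C7 alkene with the tertiary allylic alcohol results; the C8–O bond is never broken, so the 8α configuration is retained, and the hindered ester is not attacked at this temperature.

Step 8
Reactants: 14 methyl 8α-hydroxydrim-6-en-11-oate
Product: 15 drim-6-ene-8α,11-diol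
Conditions: LiAlH4, THF, 0 °C to rt
Reagents that add atoms: none
Why: Hydride reduction of the ester to the primary alcohol; the tertiary allylic alcohol and the ring alkene are inert and C9 is not epimerised.

Step 9
Reactants: 15 drim-6-ene-8α,11-diol
Product: 16 8α-hydroxydrim-6-en-11-al
Conditions: Dess–Martin periodinane, pyridine, CH2Cl2, 0 °C
Reagents that add atoms: none
Why: Dess–Martin oxidation; only the primary hydroxyl can be oxidised, and the buffered, chromium-free medium avoids both dehydration of the β-hydroxy aldehyde and oxidative transposition of the tertiary allylic alcohol.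

Step 10
Reactants: 16 8α-hydroxydrim-6-en-11-al
Product: 18 8α,12-epoxy-13,14,15,16-tetranorlabd-6-en-12-ol (lactol), via methyl enol ether 17 (not isolated)
Conditions: Ph3P(CH2OMe)Cl, KN(SiMe3)2 (0.95 equiv relative to the salt), THF, −78 to 0 °C; then aq. HCl (0.5 M), THF, 0 °C
Reagents that add atoms: (methoxymethyl)triphenylphosphonium chloride, COC[P+](c1ccccc1)(c1ccccc1)c1ccccc1.[Cl-]; water, O
Why: Wittig methoxymethylenation followed by hydrolysis of the enol ether (one-carbon homologation); the C12 aldehyde is caught by the 8α-hydroxyl as a five-membered lactol that masks both groups. The ylide is a far weaker base than an alkoxide, so without excess amide base the tertiary hydroxyl stays protonated and retro-aldol cleavage should not start.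

Step 11
Reactants: 18 8α,12-epoxy-13,14,15,16-tetranorlabd-6-en-12-ol
Product: 19 8α,12-epoxy-13,14,15,16-tetranorlabdane-6α,7α,12-triol
Conditions: OsO4 (2 mol %), N-methylmorpholine N-oxide, acetone–H2O, rt
Reagents that add atoms: N-methylmorpholine N-oxide, C[N+]1([O-])CCOCC1; water, O
Why: Upjohn syn-dihydroxylation; OsO4 should add to the α face of C6=C7 because the β face is covered by the axial methyls on C4, C10 and C8, which gives the 6α (equatorial) and 7α (axial) hydroxyls and fixes C6 in its final configuration.

Step 12
Reactants: 19 8α,12-epoxy-13,14,15,16-tetranorlabdane-6α,7α,12-triol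
Product: 20 (12E)-6α,7α,8α-trihydroxy-15-norlabd-12-en-14-al
Conditions: Ph3P=C(CH3)CHO, toluene, 80 °C
Reagents that add atoms: 2-(triphenylphosphoranylidene)propanal, CC(C=O)=P(c1ccccc1)(c1ccccc1)c1ccccc1
Why: Wittig olefination of the open hydroxy-aldehyde form of the lactol with a stabilised α-branched ylide, which should give the E trisubstituted enal (C12=C13); the neutral medium tolerates the free triol and keeps oxa-Michael closure of the 8-hydroxyl slow.

Step 13
Reactants: 20 (12E)-6α,7α,8α-trihydroxy-15-norlabd-12-en-14-al
Product: 21 (12E)-labda-12,14-diene-6α,7α,8α-triol
Conditions: RhCl(PPh3)3 (2.5 mol %), Me3SiCHN2, PPh3, i-PrOH, THF, rt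
Reagents that add atoms: trimethylsilyldiazomethane, C[Si](C)(C)C=[N+]=[N-]
Why: Rhodium-catalysed methylenation of the aldehyde: the phosphorus ylide is generated salt-free and without base from the diazo compound, PPh3 and 2-propanol, so no alkoxide forms that could add to the enal, and the C12=C13 geometry is untouched.

Step 14
Reactants: 21 (12E)-labda-12,14-diene-6α,7α,8α-triol; 22 angelic acid
Product: 24 (12E)-7α,8α-dihydroxylabda-12,14-dien-6α-yl (2Z)-2-methylbut-2-enoate, via dibutylstannylene acetal 23 (not isolated)
Conditions: Bu2SnO, MeOH, reflux, then evaporate; 22 pre-activated by 2,4,6-trichlorobenzoyl chloride, Et3N, toluene, rt; combined in toluene, 0 °C to rt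
Reagents that add atoms: none
Why: Regioselective acylation through a stannylene acetal: in tin acetals of cis-1,2-diols the equatorial oxygen (here O6) is the one acylated, while the axial O7 and the tertiary O8 stay free. The Yamaguchi mixed anhydride transfers the angeloyl group without a nucleophilic amine catalyst, which is what should keep the Z double bond from isomerising.

Step 15
Reactants: 24 (12E)-7α,8α-dihydroxylabda-12,14-dien-6α-yl (2Z)-2-methylbut-2-enoate
Product: 25 (12E)-8α-hydroxy-7-oxolabda-12,14-dien-6α-yl (2Z)-2-methylbut-2-enoate
Conditions: Dess–Martin periodinane, pyridine, CH2Cl2, 0 °C to rt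
Reagents that add atoms: none
Why: Dess–Martin oxidation of the only remaining secondary alcohol; the tertiary alcohol, diene and angelate are inert, and C6, now α to the ketone, already holds its acyloxy group in the preferred equatorial position.

Step 16
Reactants: 25 (12E)-8α-hydroxy-7-oxolabda-12,14-dien-6α-yl (2Z)-2-methylbut-2-enoate
Product: 26 (12E)-7β,8α-dihydroxylabda-12,14-dien-6α-yl (2Z)-2-methylbut-2-enoate (CNP0189082.1)
Conditions: NaBH4, CeCl3·7H2O, MeOH, −40 °C; AcOH quench
Reagents that add atoms: none
Why: Luche reduction: hydride should attack C7 axially from the α face because the β face is blocked by the adjacent axial C8 methyl, which gives the equatorial 7β-alcohol trans to both neighbours; low temperature and the acidic quench are meant to suppress acyl migration from O6 to O7.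

**Compound list**

1 | 2,2,6-trimethylcyclohexan-1-one (racemic) | CC1CCCC(C)(C)C1=O | starting material
2 | p-toluenesulfonyl hydrazide | Cc1ccc(cc1)S(=O)(=O)NN | starting material
3 | 2,2,6-trimethylcyclohexanone p-toluenesulfonylhydrazone (NHTs expected syn to C6) | CC1CCCC(C)(C)C1=NNS(=O)(=O)c1ccc(C)cc1 | intermediate
4 | 1,3,3-trimethylcyclohex-1-ene | CC1=CC(C)(C)CCC1 | intermediate
5 | methyl 3-methylbut-2-enoate | CC(C)=CC(=O)OC | starting material
6 | methyl 2-diazo-3-methylbut-3-enoate | C=C(C)C(=[N+]=[N-])C(=O)OC | intermediate
7 | methyl (1S,6R,7R)-1,5,5-trimethyl-7-(prop-1-en-2-yl)bicyclo[4.1.0]heptane-7-carboxylate (cis-fused; isopropenyl syn to the six-membered ring) | COC(=O)[C@@]1(C(C)=C)[C@@H]2C(C)(C)CCC[C@@]21C | intermediate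
8 | carbon monoxide | [C-]#[O+] | starting material
9 | methyl 6-oxo-5β-drim-8-en-11-oate (cis-fused; not isolated) | COC(=O)C1=C(C)CC(=O)[C@@H]2C(C)(C)CCC[C@@]21C | intermediate
10 | methyl 6-oxodrim-8-en-11-oate (5α-H, 10β-methyl) | COC(=O)C1=C(C)CC(=O)[C@H]2C(C)(C)CCC[C@@]21C | intermediate
11 | methyl 6-oxodrim-7-en-11-oate (9α-H; not isolated) | COC(=O)[C@H]1C(C)=CC(=O)[C@H]2C(C)(C)CCC[C@@]21C | intermediate
12 | methyl 7α,8α-epoxy-6-oxodriman-11-oate | COC(=O)[C@H]1[C@]3(C)O[C@@H]3C(=O)[C@H]2C(C)(C)CCC[C@@]21C | intermediate
13 | hydrazone of 12 at C6 (not isolated) | COC(=O)[C@H]1[C@]3(C)O[C@@H]3C(=NN)[C@H]2C(C)(C)CCC[C@@]21C | intermediate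
14 | methyl 8α-hydroxydrim-6-en-11-oate | COC(=O)[C@H]1[C@](C)(O)C=C[C@H]2C(C)(C)CCC[C@@]21C | intermediate
15 | drim-6-ene-8α,11-diol | OC[C@H]1[C@](C)(O)C=C[C@H]2C(C)(C)CCC[C@@]21C | intermediate
16 | 8α-hydroxydrim-6-en-11-al | O=C[C@H]1[C@](C)(O)C=C[C@H]2C(C)(C)CCC[C@@]21C | intermediate
17 | 12-methoxy-13,14,15,16-tetranorlabda-6,11-dien-8α-ol (E/Z mixture; not isolated) | COC=C[C@H]1[C@](C)(O)C=C[C@H]2C(C)(C)CCC[C@@]21C | intermediate
18 | 8α,12-epoxy-13,14,15,16-tetranorlabd-6-en-12-ol (lactol, both anomers) | OC1C[C@H]2[C@](C)(O1)C=C[C@H]3C(C)(C)CCC[C@@]32C | intermediate
19 | 8α,12-epoxy-13,14,15,16-tetranorlabdane-6α,7α,12-triol | OC1C[C@H]2[C@](C)(O1)[C@H](O)[C@H](O)[C@H]3C(C)(C)CCC[C@@]32C | intermediate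
20 | (12E)-6α,7α,8α-trihydroxy-15-norlabd-12-en-14-al | O=C/C(C)=C/C[C@H]1[C@](C)(O)[C@H](O)[C@H](O)[C@H]2C(C)(C)CCC[C@@]21C | intermediate
21 | (12E)-labda-12,14-diene-6α,7α,8α-triol | C=C/C(C)=C/C[C@H]1[C@](C)(O)[C@H](O)[C@H](O)[C@H]2C(C)(C)CCC[C@@]21C | intermediate
22 | angelic acid, (2Z)-2-methylbut-2-enoic acid | C/C=C(/C)C(=O)O | starting material
23 | 6α,7α-O-dibutylstannylene acetal of 21 (not isolated) | C=C/C(C)=C/C[C@H]1[C@](C)(O)[C@@H]3O[Sn](CCCC)(CCCC)O[C@@H]3[C@H]2C(C)(C)CCC[C@@]21C | intermediate
24 | (12E)-7α,8α-dihydroxylabda-12,14-dien-6α-yl (2Z)-2-methylbut-2-enoate | C=C/C(C)=C/C[C@H]1[C@](C)(O)[C@H](O)[C@H](OC(=O)/C(C)=C\C)[C@H]2C(C)(C)CCC[C@@]21C | intermediate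
25 | (12E)-8α-hydroxy-7-oxolabda-12,14-dien-6α-yl (2Z)-2-methylbut-2-enoate | C=C/C(C)=C/C[C@H]1[C@](C)(O)C(=O)[C@H](OC(=O)/C(C)=C\C)[C@H]2C(C)(C)CCC[C@@]21C | intermediate
26 | (12E)-7β,8α-dihydroxylabda-12,14-dien-6α-yl (2Z)-2-methylbut-2-enoate, CNP0189082.1 | C=C/C(C)=C/C[C@H]1[C@](C)(O)[C@@H](O)[C@H](OC(=O)/C(C)=C\C)[C@H]2C(C)(C)CCC[C@@]21C | target

**Step count and weak points**

Total: 16 steps. Longest linear sequence: 15 steps (from 1 to 26 through steps 1, 2 and 4–16; step 3 is a one-step branch from 5).

Least certain steps:

**Step 4 (labelled).** Most likely failure: the bulky carbenoid reacts too slowly with the hindered alkene, so that carbene dimerisation or cyclisation of 6 to a pyrazole takes over. Insertion into the allylic C–H bonds next to the methyl-bearing carbon may also compete. The enantioface selection could be low. The fallback sets out from 4 and returns at 7 by known reaction types. Copper-catalysed asymmetric cyclopropanation with methyl diazoacetate (CuOTf, monovalent copper, with tert-butyl-bis(oxazoline) of the required handedness), a method established for trisubstituted alkenes, would give methyl 1,5,5-trimethylbicyclo[4.1.0]heptane-7-carboxylate F1 as an exo/endo mixture. Deprotonation with LiN(i-Pr)2 at −78 °C and C-acylation with acetyl chloride would give methyl 7-acetyl-1,5,5-trimethylbicyclo[4.1.0]heptane-7-carboxylate F2. Wittig methylenation (Ph3P=CH2, THF) would give 7 together with its C7 epimer F3; both enter step 5 because that carbon becomes trigonal there.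

**Step 5 (key step).** Most likely failure: opening of the cyclopropane at the wrong bond (C9–C10, toward the tertiary C10), or isomerisation of the donor–acceptor cyclopropane to open-chain dienoates or a cyclopentene before CO is taken up. Both proximal bonds are flanked by quaternary carbons, so oxidative addition may also be slow. The fallback sets out from 7 and returns at 10: a stoichiometric photochemical iron carbonyl route (Fe(CO)5, hν, CO, 2-propanol, rt, then DBU). Here a small iron tricarbonyl fragment first binds the alkene and then forms the σ-alkyl π-allyl acyl complex, which changes the metal, the activation mode and the steric demand. It makes no new compound.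

**Step 6.** Most likely failure: poor control of C9 (epoxidation of the wrong C9 epimer of 11) or of the face of attack, and base-induced opening of the epoxide of 12 by the ester enolate. The fallback sets out from 10 (taken as the 8-ene, regenerated if necessary by kinetic protonation of its dienolate) and returns at 14. Dimethyldioxirane in acetone would epoxidise the C8=C9 bond from the α face to give methyl 8α,9α-epoxy-6-oxodriman-11-oate F4. Cp2TiCl (trivalent titanium, from Cp2TiCl2 and zinc) would cleave the C9–O bond, and protonation of the titanium enolate from the open α face would give methyl 8α-hydroxy-6-oxodriman-11-oate F5 with 9α-H fixed kinetically. KN(SiMe3)2 and N-phenyltriflimide would give the C6 enol triflate, methyl 8α-hydroxy-6-(trifluoromethylsulfonyloxy)drim-6-en-11-oate F6. Formate reduction (Pd(OAc)2, PPh3, Bu3N, HCO2H, DMF) would then give 14.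

**Step 10.** Most likely failure: retro-aldol cleavage or dehydration of the β-hydroxy aldehyde under the ylide conditions, or ionisation of the tertiary allylic C8–O bond during the acidic hydrolysis. The fallback sets out from 16 and returns at 18 and uses neither strong base nor acid. The rhodium-catalysed methylenation of step 13 applied to 16 would give 13,14,15,16-tetranorlabda-6,11-dien-8α-ol F7. Hydroboration of the monosubstituted alkene with 9-BBN and oxidation (H2O2, NaOH) would give 13,14,15,16-tetranorlabd-6-ene-8α,12-diol F8. Dess–Martin oxidation of the primary alcohol would give the aldehyde, which closes to 18.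

**Step 14.** Most likely failure: insufficient regioselectivity between O6 and O7 (the equatorial O6 is flanked by the C4 gem-dimethyl group), followed by acyl migration within the cis-diol; Z to E isomerisation of the acyl group is the second concern. The fallback sets out from 20 and returns at 25 and differentiates the two hydroxyls by oxidation instead of acylation. Brominolysis of the stannylene acetal of 20 (Bu2SnO, then Br2, CH2Cl2, molecular sieves) oxidises the axial hydroxyl of a cis-diol and would give (12E)-6α,8α-dihydroxy-7-oxo-15-norlabd-12-en-14-al F9. The methylenation of step 13, which is selective for aldehydes, would give (12E)-6α,8α-dihydroxylabda-12,14-dien-7-one F10. Yamaguchi esterification of the single secondary hydroxyl with 22 would give 25.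

## Further compounds

F1 | step 4 | methyl 1,5,5-trimethylbicyclo[4.1.0]heptane-7-carboxylate (ring fusion as in 7; exo/endo mixture at C7) | COC(=O)C1[C@@H]2C(C)(C)CCC[C@@]21C
F2 | step 4 | methyl 7-acetyl-1,5,5-trimethylbicyclo[4.1.0]heptane-7-carboxylate (ring fusion as in 7; C7 epimers) | COC(=O)C1(C(C)=O)[C@@H]2C(C)(C)CCC[C@@]21C
F3 | step 4 | methyl (1S,6R,7S)-1,5,5-trimethyl-7-(prop-1-en-2-yl)bicyclo[4.1.0]heptane-7-carboxylate (C7 epimer of 7) | COC(=O)[C@]1(C(C)=C)[C@@H]2C(C)(C)CCC[C@@]21C
F0 | step 5 | none | none
F4 | step 6 | methyl 8α,9α-epoxy-6-oxodriman-11-oate | COC(=O)[C@]13O[C@]3(C)CC(=O)[C@H]2C(C)(C)CCC[C@@]21C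
F5 | step 6 | methyl 8α-hydroxy-6-oxodriman-11-oate | COC(=O)[C@H]1[C@](C)(O)CC(=O)[C@H]2C(C)(C)CCC[C@@]21C
F6 | step 6 | methyl 8α-hydroxy-6-(trifluoromethylsulfonyloxy)drim-6-en-11-oate | COC(=O)[C@H]1[C@](C)(O)C=C(OS(=O)(=O)C(F)(F)F)[C@H]2C(C)(C)CCC[C@@]21C
F7 | step 10 | 13,14,15,16-tetranorlabda-6,11-dien-8α-ol | C=C[C@H]1[C@](C)(O)C=C[C@H]2C(C)(C)CCC[C@@]21C
F8 | step 10 | 13,14,15,16-tetranorlabd-6-ene-8α,12-diol | OCC[C@H]1[C@](C)(O)C=C[C@H]2C(C)(C)CCC[C@@]21C
F9 | step 14 | (12E)-6α,8α-dihydroxy-7-oxo-15-norlabd-12-en-14-al | O=C/C(C)=C/C[C@H]1[C@](C)(O)C(=O)[C@H](O)[C@H]2C(C)(C)CCC[C@@]21C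
F10 | step 14 | (12E)-6α,8α-dihydroxylabda-12,14-dien-7-one | C=C/C(C)=C/C[C@H]1[C@](C)(O)C(=O)[C@H](O)[C@H]2C(C)(C)CCC[C@@]21C
A1 | alternative 1 | trienimide: 3-[(2E,8E,10Z)-11-(tert-butyldimethylsilyloxy)-3,7,7-trimethyldodeca-2,8,10-trienoyl]oxazolidin-2-one | C/C(O[Si](C)(C)C(C)(C)C)=C/C=C/C(C)(C)CCC/C(C)=C/C(=O)N1CCOC1=O
A2 | alternative 1 | cycloadduct: 8α-(tert-butyldimethylsilyloxy)drim-6-en-11-oyl oxazolidinone | O=C(N3CCOC3=O)[C@H]1[C@](C)(O[Si](C)(C)C(C)(C)C)C=C[C@H]2C(C)(C)CCC[C@@]21C
A3 | alternative 2 | 2,6-dimethyl-1,4-benzoquinone | CC1=CC(=O)C=C(C)C1=O
A4 | alternative 2 | allylidenecyclopropane | C=CC=C1CC1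
A5 | alternative 2 | trans-fused enedione with C4 spirocyclopropane | O=C1C(C)=CC(=O)[C@H]2C3(CC3)C=CC[C@@]21C
A6 | alternative 3 | ynoate: ethyl 4-hydroxy-5-(4-methoxybenzyloxy)-4-methyl-6-(triethylsilyloxy)-6-(2,6,6-trimethylcyclohex-2-en-1-yl)hex-2-ynoate, configured as in A7 | CCOC(=O)C#C[C@](C)(O)[C@@H](OCc1ccc(OC)cc1)[C@H](O[Si](CC)(CC)CC)[C@H]1C(C)(C)CCC=C1C
A7 | alternative 3 | decalin with exocyclic C9=C11 enoate | CCOC(=O)/C=C1/[C@](C)(O)[C@@H](OCc3ccc(OC)cc3)[C@H](O[Si](CC)(CC)CC)[C@H]2C(C)(C)CCC[C@@]21C
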